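## Analysis of the target

The target is a humulane-type acid: an eleven-membered carbocycle, numbered here C1–C11, with C1 carrying the carboxyl carbon C13, C1=C2 as the ring alkene, C5 carrying the exocyclic methylene C12, C6 the free carbinol, C8 the gem-dimethyl carbon and C10 the angeloyloxy carbon. This numbering is used for the corresponding atoms of all intermediates (systematic names carry their own locants). C1=C2 is trisubstituted and E, so C3 is cis to C11 (a cis-cycloundecene) and trans to C13. The only stereocentres, C6 (S) and C10 (S), are 1,5-related across the quaternary C8, so neither can be expected to control the other. Sensitive groups are the angelate (Z to E isomerisation to the tiglate), the γ-acyloxy acid (a free C10 hydroxyl would lactonise onto C13), the allylic alcohol next to a 1,1-disubstituted alkene, and, in late intermediates, an α-methylene ketone. The difficulty is the medium ring, whose transannular strain makes end-to-end closure slow, combined with a trisubstituted enoate of fixed geometry inside that ring and two stereocentres that each need reagent control. Three features are used: O–C10–C11–C1–C13 is a latent γ-lactone ring; O–C6–C5(=C12)–C4–C3–C2=C1 is the pattern left by an oxy-Cope rearrangement of a C6 carbinol with vinyl groups on C6 and C1, followed by methylenation of the C5 enolate; and once C2–C5 are removed, the remaining seven-membered ring C1/C6–C11 holds C6–C11 with the C8 gem-dimethyl group, which is the ring of dimedone.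

## Retrosynthetic reasoning

**25 ⇐ 24 ⇐ 21 (acyl C–O bond at O–C10; C13–O bond re-formed).** The angelate and the free acid are treated as the two halves of a lactone. Removing the angeloyl group and joining O–C10 to C13 gives the bridged lactone 21, with C6–OH silylated. The lactone protects both functions through the whole route with no extra steps. Forward, 21 is opened and the C10 alkoxide is acylated with 22 in the same flask, so the γ-hydroxy acid never exists in neutral form; desilylation ends the synthesis.

**21 ⇐ 20 ⇐ 19 ⇐ 17 (C6–H; C5=C12).** C6 is the one stereocentre that cannot be relayed from C10, so it is made last on the ring, by reagent-controlled reduction of the α-methylene ketone 19. The enone is unmasked from the Mannich base 17, which keeps the reactive enone out of the key step.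

**17 ⇐ 13 + 14 (key: C3–C4 cut, C1–C6 re-joined; C5–C12 cut).** Cutting C3–C4 and reconnecting C1 to C6 turns the eleven-membered ring into a cycloheptanol with vinyl groups on C6 and C1, compound 13. This cut is chosen, and not an end-to-end cut, because the forward reaction is a ring expansion through a six-membered transition state: it forms the medium ring, creates C1=C2 with its geometry, and leaves a regiodefined C5 enolate for C12. The lactone bridge in 13 is what makes the geometry predictable.

**13 ⇐ 11 + 12 (C5–C6).** The C6 vinyl group is added to ketone 11. The forward step has to deliver it anti to C13.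

**11 ⇐ 10 (C1–C6).** The cycloheptanone is opened between C1 and C6 to the ester 10. Forward, the lactone dienolate is acylated at C1 by the C6 ester; the tether fixes the configuration at C1 from C10.

**10 ⇐ 7 + 8 (C1=C2) and 7 ⇐ 5 (C10–H).** C2 and C3 come from 8 by olefination at C1. The C10 stereocentre comes from ester-directed asymmetric hydrogenation of the 4-oxo diester 5, the only point where the two sides of the C10 ketone differ strongly enough for a catalyst to tell them apart.

**5 ⇐ 3 ⇐ 1 + 2 (C6–C11 re-joined; C11–C1 cut).** Re-joining C6 to C11 closes 5 to an alkylated dimedone 3, which comes from 1 and 2. Dimedone supplies C6–C11 with both oxygens and the gem-dimethyl group; 2 supplies C1 and C13. Forward, C-alkylation and retro-Claisen opening place C1 between C11 and C6 for the later seven-ring closure.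

## Alternatives that were turned down

**Alternative 1:** the textbook cut at C5–C6. The forward key step is an intramolecular Nozaki–Hiyama–Kishi addition of the 2-bromoalkene in A1 to its C6 aldehyde. It was turned down for three reasons. It closes the eleven-membered ring end to end under high dilution and pays the full transannular strain with no pre-organisation. The new C6 carbinol is 1,5 to C10 across C8, so no substrate control is expected and an oxidation/reduction pair would still be needed. A1 also needs the C6 ester reduced to an aldehyde in the presence of the lactone, which costs three redox steps.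

**Alternative 2:** cut at C1=C2. The forward key step is ring-closing metathesis of the α-methylene lactone and the terminal alkene of diene A2. It was turned down because it asks for metathesis between an electron-poor 1,1-disubstituted alkene and a terminal alkene to give a trisubstituted alkene inside a strained ring, where oligomerisation and isomerisation of the α-methylene lactone to the butenolide compete. The C1=C2 geometry would be left to kinetic chance. Both stereocentres would also have to be set in a long linear sequence before the uncertain step.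

**Alternative 3:** re-join C6–C11. The forward key step is retro-aldol ring expansion of the dimedone-derived bicyclo[5.4.0] ketol A3 to the cycloundecenedione A4. It is short and the cycloheptene fixes the C1=C2 geometry. It was turned down because C10 emerges as a ketone flanked by two methylene groups (C9, C11), for which no dependable enantioselective reduction exists. C1=C2 can also migrate to C11=C1 into conjugation with that ketone, and the C6 and C10 ketones would have to be told apart afterwards.

Key step: step 7

## Route

Assumption: the sense of induction in step 3 is taken to be that known for simple 4-oxo esters; compounds 1, 2, 8, 12, 14 and 22 are taken as commercial.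

Step 1
Reactants: 1 dimedone (5,5-dimethylcyclohexane-1,3-dione); 2 methyl bromoacetate
Product: 3 methyl 2-(4,4-dimethyl-2,6-dioxocyclohexyl)acetate
Conditions: NaOMe (1.0 equiv), MeOH, reflux
Reagents that add atoms: none
Why: C-alkylation of the dimedone enolate by an α-halo ester (a protic medium favours C over O); it joins C11 to C1 and brings in C13.

Step 2
Reactants: 3 methyl 2-(4,4-dimethyl-2,6-dioxocyclohexyl)acetate
Product: 5 dimethyl 6,6-dimethyl-4-oxooctanedioate, via keto diacid 4 (not isolated)
Conditions: aq. NaOH (4 M), reflux; HCl to pH 1, evaporate; MeOH, H2SO4 (cat.), reflux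
Reagents that add atoms: sodium hydroxide, [Na+].[OH-]; methanol, CO
Why: Retro-Claisen cleavage of the 2-alkyl-1,3-dione: hydroxide adds to a ring carbonyl and C6–C11 breaks, made irreversible by carboxylate formation; Fischer esterification then gives the diester.

Step 3
Reactants: 5 dimethyl 6,6-dimethyl-4-oxooctanedioate
Product: 7 methyl 3,3-dimethyl-4-[(2R)-5-oxooxolan-2-yl]butanoate, via hydroxy diester 6 (not isolated)
Conditions: [RuCl((S)-BINAP)(p-cymene)]Cl (1 mol %), H2 (60 bar), MeOH, 50 °C; then TsOH (cat.), PhMe, 80 °C
Reagents that add atoms: none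
Why: Ester-directed asymmetric hydrogenation of a 4-oxo ester (Noyori type); the C13 ester, three atoms from the ketone, should direct and the (S)-ligand should give the topicity of (S)-γ-valerolactone, here named R because C9 outranks C11. The hydroxy ester should close to the γ-lactone on C13, not the δ-lactone on C6, because the C6 ester is neopentyl-shielded and γ-lactones are favoured.

Step 4
Reactants: 7 methyl 3,3-dimethyl-4-[(2R)-5-oxooxolan-2-yl]butanoate; 8 acetaldehyde
Product: 10 methyl 4-[(2S,4E)-4-ethylidene-5-oxooxolan-2-yl]-3,3-dimethylbutanoate, via phosphonate 9 (not isolated)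
Conditions: LDA (1.1 equiv), THF, −78 °C; ClP(O)(OEt)2; LDA (2.1 equiv), −78 → 0 °C; then 8, −78 °C → rt
Reagents that add atoms: none
Why: Enolate O-phosphorylation and base-induced 1,3-phosphorus shift give the α-phosphono lactone anion, which undergoes Horner–Wadsworth–Emmons olefination in the same flask. The E isomer is expected to dominate, but both isomers give the same dienolate in step 5.

Step 5
Reactants: 10 methyl 4-[(2S,4E)-4-ethylidene-5-oxooxolan-2-yl]-3,3-dimethylbutanoate
Product: 11 (1R,6S)-1-ethenyl-4,4-dimethyl-7-oxabicyclo[4.2.1]nonane-2,8-dione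
Conditions: LDA (1.2 equiv), THF/DMPU, −78 → −20 °C; sat. aq. NH4Cl at −78 °C
Reagents that add atoms: none
Why: γ-Deprotonation at C3 gives the extended lactone dienolate, which is acylated at its α-carbon C1 by the C6 ester (intramolecular Claisen, Dieckmann type, seven-membered ring). The tether from C10 reaches only one face of the lactone, so C1 is set cis-bridged as a consequence of C10.

Step 6
Reactants: 11 (1R,6S)-1-ethenyl-4,4-dimethyl-7-oxabicyclo[4.2.1]nonane-2,8-dione; 12 vinylmagnesium bromide
Product: 13 (1R,2S,6S)-1,2-diethenyl-2-hydroxy-4,4-dimethyl-7-oxabicyclo[4.2.1]nonan-8-one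
Conditions: CeCl3 (anhydrous, 1.5 equiv), 12 (1.5 equiv), THF, −78 °C
Reagents that add atoms: none
Why: Organocerium 1,2-addition to the ketone (the lactone is less electrophilic and enolisation is suppressed). Attack is expected anti to the C1–C13 bond (Felkin–Anh) and from the side of the one-atom bridge C11, which places the new vinyl group anti to C13 and sets C6 of the carbinol as drawn.

Step 7
Reactants: 13 (1R,2S,6S)-1,2-diethenyl-2-hydroxy-4,4-dimethyl-7-oxabicyclo[4.2.1]nonan-8-one; 14 Eschenmoser's salt (N,N-dimethylmethyleneiminium iodide)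
Product: 17 (1E,10S)-5-[(dimethylamino)methyl]-8,8-dimethyl-11-oxabicyclo[8.2.1]tridec-1-ene-6,12-dione (C5 epimers), via potassium alkoxide 15 (not isolated), via potassium enolate 16 (not isolated)
Conditions: KHMDS (1.2 equiv), 18-crown-6 (1.5 equiv), THF, −78 → 0 °C; then 14 (2 equiv), −78 °C → rt
Reagents that add atoms: none
Why: Anionic oxy-Cope rearrangement: alkoxide 15 undergoes a [3,3] shift of the 1,5-diene C4=C5–C6–C1–C2=C3, forming C3–C4 and breaking C1–C6, which is weakened by the oxyanion on C6 and the lactone carbonyl on C1. The closest known reaction type is the four-carbon ring expansion of 1,2-divinylcycloalkanols, also known for carbinols made from α-vinyl β-keto esters. The eleven-membered ring is not closed end to end: it arises by ring expansion of the cycloheptane through a six-membered chair transition state, and the lactone bridge C13–O–C10 is carried over unchanged (bicyclo[4.2.1] to bicyclo[8.2.1]). No stereocentre of the target is created: C1 and C6 become sp2, C10 is untouched, and C5 of 17 forms as an epimer mixture that is erased in step 8. The selectivity needed is the C1=C2 geometry: the bridge fixes C13 and C11 on C1, the C6 vinyl group is anti to C13, and the only chair then has C11 pseudo-axial and C13 pseudo-equatorial, so C3 ends cis to C11 and trans to C13 (1E), as in the target. The same geometry is the one a chain from C2 to C10 fits best, so a stepwise retro-aldol/vinylogous Michael path should converge on it. The enolate 16 is released regiospecifically as C5=C6, so the Mannich reaction with 14 places C12 on C5 and not on C7. Transannular attack of C5 on C13 is excluded because C3 is trans to C13 across C1=C2.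

Step 8
Reactants: 17 (1E,10S)-5-[(dimethylamino)methyl]-8,8-dimethyl-11-oxabicyclo[8.2.1]tridec-1-ene-6,12-dione
Product: 19 (1E,10S)-8,8-dimethyl-5-methylidene-11-oxabicyclo[8.2.1]tridec-1-ene-6,12-dione, via ammonium iodide 18 (not isolated)
Conditions: MeI (5 equiv), CH2Cl2, rt; then sat. aq. NaHCO3, rt
Reagents that add atoms: none
Why: N-methylation followed by E1cB (Hofmann-type) loss of trimethylamine from the β-ammonio ketone gives the α-methylene ketone under mild conditions; both C5 epimers converge.

Step 9
Reactants: 19 (1E,10S)-8,8-dimethyl-5-methylidene-11-oxabicyclo[8.2.1]tridec-1-ene-6,12-dione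
Product: 20 (1E,6S,10S)-6-hydroxy-8,8-dimethyl-5-methylidene-11-oxabicyclo[8.2.1]tridec-1-en-12-one
Conditions: (R)-2-methyl-CBS-oxazaborolidine (0.5 equiv), catecholborane (1.5 equiv), PhMe, −78 °C
Reagents that add atoms: none
Why: Corey–Bakshi–Shibata 1,2-reduction of an enone: the α-branched alkenyl group (C5) acts as the large substituent and the C7 methylene as the small one, so the (R)-catalyst should give the (6S)-alcohol; lactone and enoate are inert.

Step 10
Reactants: 20 (1E,6S,10S)-6-hydroxy-8,8-dimethyl-5-methylidene-11-oxabicyclo[8.2.1]tridec-1-en-12-one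
Product: 21 (1E,6S,10S)-6-{[tert-butyl(dimethyl)silyl]oxy}-8,8-dimethyl-5-methylidene-11-oxabicyclo[8.2.1]tridec-1-en-12-one
Conditions: TBSCl, imidazole, DMF, rt
Reagents that add atoms: tert-butyldimethylsilyl chloride, CC(C)(C)[Si](C)(C)Cl
Why: Silylation of the only hydroxyl, so that C10–O is the only alkoxide in step 11.

Step 11
Reactants: 21 (1E,6S,10S)-6-{[tert-butyl(dimethyl)silyl]oxy}-8,8-dimethyl-5-methylidene-11-oxabicyclo[8.2.1]tridec-1-en-12-one; 22 angelic anhydride [(2Z)-2-methylbut-2-enoic anhydride]
Product: 24 (1E,6S,10S)-6-{[tert-butyl(dimethyl)silyl]oxy}-8,8-dimethyl-5-methylidene-10-{[(2Z)-2-methylbut-2-enoyl]oxy}cycloundec-1-ene-1-carboxylic acid, via lithium carboxylate 23 (not isolated)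
Conditions: LiOH·H2O (1.5 equiv), THF/H2O, rt; evaporate, azeotrope with PhMe; LiHMDS (1.5 equiv), THF, −40 °C; 22 (2.5 equiv), −40 → 0 °C; aq. NaHCO3, then 1 M HCl to pH 4
Reagents that add atoms: lithium hydroxide, [Li+].[OH-]
Why: Saponification opens the lactone at the acyl carbon (C10 configuration kept). The C10 alkoxide of the carboxylate salt is then acylated by the anhydride, an alkoxide acylation for which Z to E isomerisation is not expected at low temperature. The hydroxy acid is never neutral, so it cannot relactonise, and any mixed anhydride at C13 is hydrolysed on work-up.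

Step 12
Reactants: 24 (1E,6S,10S)-6-{[tert-butyl(dimethyl)silyl]oxy}-8,8-dimethyl-5-methylidene-10-{[(2Z)-2-methylbut-2-enoyl]oxy}cycloundec-1-ene-1-carboxylic acid
Product: 25 (1E,6S,10S)-6-hydroxy-8,8-dimethyl-5-methylidene-10-{[(2Z)-2-methylbut-2-enoyl]oxy}cycloundec-1-ene-1-carboxylic acid (target)
Conditions: HF·pyridine, THF/pyridine, 0 °C → rt
Reagents that add atoms: none
Why: Fluoride-mediated desilylation under buffered conditions that should leave the angelate, the acid and the allylic alcohol untouched.

## Compound list

1 | dimedone (5,5-dimethylcyclohexane-1,3-dione) | CC1(C)CC(=O)CC(=O)C1 | starting material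
2 | methyl bromoacetate | COC(=O)CBr | starting material
3 | methyl 2-(4,4-dimethyl-2,6-dioxocyclohexyl)acetate | COC(=O)CC1C(=O)CC(C)(C)CC1=O | intermediate
4 | 6,6-dimethyl-4-oxooctanedioic acid | OC(=O)CCC(=O)CC(C)(C)CC(=O)O | intermediate (not isolated)
5 | dimethyl 6,6-dimethyl-4-oxooctanedioate | COC(=O)CCC(=O)CC(C)(C)CC(=O)OC | intermediate
6 | dimethyl (4R)-4-hydroxy-6,6-dimethyloctanedioate | COC(=O)CC[C@@H](O)CC(C)(C)CC(=O)OC | intermediate (not isolated)
7 | methyl 3,3-dimethyl-4-[(2R)-5-oxooxolan-2-yl]butanoate | COC(=O)CC(C)(C)C[C@H]1CCC(=O)O1 | intermediate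
8 | acetaldehyde | CC=O | starting material
9 | methyl 4-[(2S)-4-(diethoxyphosphoryl)-5-oxooxolan-2-yl]-3,3-dimethylbutanoate (C4 epimers; present as its lithium enolate) | COC(=O)CC(C)(C)C[C@H]1CC(P(=O)(OCC)OCC)C(=O)O1 | intermediate (not isolated)
10 | methyl 4-[(2S,4E)-4-ethylidene-5-oxooxolan-2-yl]-3,3-dimethylbutanoate | COC(=O)CC(C)(C)C[C@H]1C/C(=C\C)C(=O)O1 | intermediate
11 | (1R,6S)-1-ethenyl-4,4-dimethyl-7-oxabicyclo[4.2.1]nonane-2,8-dione | C=C[C@]12C[C@H](CC(C)(C)CC1=O)OC2=O | intermediate
12 | vinylmagnesium bromide | C=C[Mg]Br | starting material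
13 | (1R,2S,6S)-1,2-diethenyl-2-hydroxy-4,4-dimethyl-7-oxabicyclo[4.2.1]nonan-8-one | C=C[C@]12C[C@H](CC(C)(C)C[C@]1(O)C=C)OC2=O | intermediate
14 | Eschenmoser's salt (N,N-dimethylmethyleneiminium iodide) | C=[N+](C)C.[I-] | starting material
15 | potassium (1R,2S,6S)-1,2-diethenyl-4,4-dimethyl-8-oxo-7-oxabicyclo[4.2.1]nonan-2-olate | [K+].C=C[C@]12C[C@H](CC(C)(C)C[C@]1([O-])C=C)OC2=O | intermediate (not isolated)
16 | potassium (1E,10S)-8,8-dimethyl-12-oxo-11-oxabicyclo[8.2.1]trideca-1,5-dien-6-olate | [K+].[O-]C1=CCC/C=C2\C[C@H](CC(C)(C)C1)OC2=O | intermediate (not isolated)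
17 | (1E,10S)-5-[(dimethylamino)methyl]-8,8-dimethyl-11-oxabicyclo[8.2.1]tridec-1-ene-6,12-dione (C5 epimers) | CN(C)CC1CC/C=C2\C[C@H](CC(C)(C)CC1=O)OC2=O | intermediate
18 | [(1E,10S)-8,8-dimethyl-6,12-dioxo-11-oxabicyclo[8.2.1]tridec-1-en-5-yl]-N,N,N-trimethylmethanaminium iodide | C[N+](C)(C)CC1CC/C=C2\C[C@H](CC(C)(C)CC1=O)OC2=O.[I-] | intermediate (not isolated)
19 | (1E,10S)-8,8-dimethyl-5-methylidene-11-oxabicyclo[8.2.1]tridec-1-ene-6,12-dione | C=C1CC/C=C2\C[C@H](CC(C)(C)CC1=O)OC2=O | intermediate
20 | (1E,6S,10S)-6-hydroxy-8,8-dimethyl-5-methylidene-11-oxabicyclo[8.2.1]tridec-1-en-12-one | C=C1CC/C=C2\C[C@H](CC(C)(C)C[C@@H]1O)OC2=O | intermediate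
21 | (1E,6S,10S)-6-{[tert-butyl(dimethyl)silyl]oxy}-8,8-dimethyl-5-methylidene-11-oxabicyclo[8.2.1]tridec-1-en-12-one | C=C1CC/C=C2\C[C@H](CC(C)(C)C[C@@H]1O[Si](C)(C)C(C)(C)C)OC2=O | intermediate
22 | angelic anhydride [(2Z)-2-methylbut-2-enoic anhydride] | C/C=C(/C)C(=O)OC(=O)/C(C)=C\C | starting material
23 | lithium (1E,6S,10S)-6-{[tert-butyl(dimethyl)silyl]oxy}-10-hydroxy-8,8-dimethyl-5-methylidenecycloundec-1-ene-1-carboxylate | [Li+].C=C1CC/C=C(/C(=O)[O-])C[C@@H](O)CC(C)(C)C[C@@H]1O[Si](C)(C)C(C)(C)C | intermediate (not isolated)
24 | (1E,6S,10S)-6-{[tert-butyl(dimethyl)silyl]oxy}-8,8-dimethyl-5-methylidene-10-{[(2Z)-2-methylbut-2-enoyl]oxy}cycloundec-1-ene-1-carboxylic acid | C=C1CC/C=C(/C(=O)O)C[C@@H](OC(=O)/C(C)=C\C)CC(C)(C)C[C@@H]1O[Si](C)(C)C(C)(C)C | intermediate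
25 | (1E,6S,10S)-6-hydroxy-8,8-dimethyl-5-methylidene-10-{[(2Z)-2-methylbut-2-enoyl]oxy}cycloundec-1-ene-1-carboxylic acid | C=C1CC/C=C(/C(=O)O)C[C@@H](OC(=O)/C(C)=C\C)CC(C)(C)C[C@@H]1O | target

## Step count and risk

Total step count: 12. Longest linear sequence: 12 steps (from 1).

**Step 7 (key step).** Two processes could defeat it. Heterolytic retro-aldol cleavage of C1–C6 could outrun the concerted shift, with loss of the open-chain vinyl ketone by polymerisation. Poor facial selectivity in step 6 could deliver the C6 epimer of 13, whose only chair leads to the 1Z alkene. The fallback gives up the ring expansion for a reductive macrocyclisation at C5–C6; it sets out from 7 and returns at 19. Lactone 7 is olefinated as in step 4 with pent-4-ynal in place of 8 to give the pentynylidene lactone ester F1. Saponification of both acyl groups and acidification (the γ-hydroxy acid relactonises) gives the lactone acid F2. Mixed-anhydride activation (i-BuOCOCl, N-methylmorpholine) and NaBH4 give the primary alcohol F3, and Dess–Martin oxidation gives the ynal F4. Nickel(0)-catalysed reductive ynal macrocyclisation (Ni(cod)2, a bulky N-heterocyclic carbene ligand to direct bond formation to the internal alkyne carbon, Et3SiH, high dilution) should give the macrocyclic triethylsilyl ether F5 as C6 epimers. Fluoride gives the epimeric allylic alcohols F6, and Dess–Martin oxidation converges them on 19.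

**Step 5.** The acylation forms a quaternary, non-enolisable β-keto lactone, so the methoxide set free can reverse it (retro-Claisen) or open the lactone; enolisation of the ester at C7 would also shut the electrophile down. The fallback uses an acyl donor whose tetrahedral adduct is stable; it sets out from 10 and returns at 11. Saponification and acidification of 10 give the ethylidene lactone acid F7, CDI and N,O-dimethylhydroxylamine give the Weinreb amide F8, and the dienolate of F8 (LDA, −78 °C) should give 11 on work-up.

**Step 11.** Acylation of the carboxylate by 22 could precede acylation of the C10 alkoxide and lead back to the lactone, and the strongly basic medium could isomerise the angeloyl group. The fallback protects the acid first; it sets out from 21 and returns at 24. Saponification of 21 and alkylation of the carboxylate with allyl bromide give the hydroxy allyl ester F11. Yamaguchi-type esterification with angelic acid (2,4,6-trichlorobenzoyl chloride, Et3N, PhMe) gives the allyl ester angelate F12, and Pd(PPh3)4/morpholine removes the allyl group to give 24.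

**Step 9.** Facial discrimination could be poor because the small substituent C7 is a neopentyl-type methylene and the bicyclic substrate may be mismatched with the catalyst. The fallback relies on separation and inversion; it sets out from 19 and returns at 20. Luche reduction gives 20 together with the (6R)-epimeric alcohol F9, which is a diastereomer and separable. Mitsunobu esterification of F9 with 4-nitrobenzoic acid inverts C6 to the (6S) 4-nitrobenzoate F10, and mild methanolysis (K2CO3, MeOH, 0 °C) gives 20.

**Step 3.** Enantioselectivity could be eroded by the hindered, neopentyl-flanked ketone or by competing direction from the remote C6 ester, and some δ-lactone could form. The fallback replaces the metal catalyst by a ketoreductase with cofactor recycling, selected for the (4R)-alcohol, followed by the same acid lactonisation; it sets out from 5, returns at 7 and makes no new compound (F0).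

## Further compounds

F1 | step 7 | methyl 3,3-dimethyl-4-[(2S,4E)-5-oxo-4-(pent-4-yn-1-ylidene)oxolan-2-yl]butanoate | COC(=O)CC(C)(C)C[C@H]1C/C(=C\CCC#C)C(=O)O1
F2 | step 7 | 3,3-dimethyl-4-[(2S,4E)-5-oxo-4-(pent-4-yn-1-ylidene)oxolan-2-yl]butanoic acid | OC(=O)CC(C)(C)C[C@H]1C/C(=C\CCC#C)C(=O)O1
F3 | step 7 | (3E,5S)-5-(4-hydroxy-2,2-dimethylbutyl)-3-(pent-4-yn-1-ylidene)oxolan-2-one | OCCC(C)(C)C[C@H]1C/C(=C\CCC#C)C(=O)O1
F4 | step 7 | 3,3-dimethyl-4-[(2S,4E)-5-oxo-4-(pent-4-yn-1-ylidene)oxolan-2-yl]butanal | O=CCC(C)(C)C[C@H]1C/C(=C\CCC#C)C(=O)O1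
F5 | step 7 | (1E,10S)-8,8-dimethyl-5-methylidene-6-[(triethylsilyl)oxy]-11-oxabicyclo[8.2.1]tridec-1-en-12-one (C6 epimers) | C=C1CC/C=C2\C[C@H](CC(C)(C)CC1O[Si](CC)(CC)CC)OC2=O
F6 | step 7 | (1E,10S)-6-hydroxy-8,8-dimethyl-5-methylidene-11-oxabicyclo[8.2.1]tridec-1-en-12-one (C6 epimers) | C=C1CC/C=C2\C[C@H](CC(C)(C)CC1O)OC2=O
F7 | step 5 | 4-[(2S,4E)-4-ethylidene-5-oxooxolan-2-yl]-3,3-dimethylbutanoic acid | OC(=O)CC(C)(C)C[C@H]1C/C(=C\C)C(=O)O1
F8 | step 5 | 4-[(2S,4E)-4-ethylidene-5-oxooxolan-2-yl]-N-methoxy-N,3,3-trimethylbutanamide | CON(C)C(=O)CC(C)(C)C[C@H]1C/C(=C\C)C(=O)O1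
F11 | step 11 | prop-2-en-1-yl (1E,6S,10S)-6-{[tert-butyl(dimethyl)silyl]oxy}-10-hydroxy-8,8-dimethyl-5-methylidenecycloundec-1-ene-1-carboxylate | C=C1CC/C=C(/C(=O)OCC=C)C[C@@H](O)CC(C)(C)C[C@@H]1O[Si](C)(C)C(C)(C)C
F12 | step 11 | prop-2-en-1-yl (1E,6S,10S)-6-{[tert-butyl(dimethyl)silyl]oxy}-8,8-dimethyl-5-methylidene-10-{[(2Z)-2-methylbut-2-enoyl]oxy}cycloundec-1-ene-1-carboxylate | C=C1CC/C=C(/C(=O)OCC=C)C[C@@H](OC(=O)/C(C)=C\C)CC(C)(C)C[C@@H]1O[Si](C)(C)C(C)(C)C
F9 | step 9 | (1E,6R,10S)-6-hydroxy-8,8-dimethyl-5-methylidene-11-oxabicyclo[8.2.1]tridec-1-en-12-one | C=C1CC/C=C2\C[C@H](CC(C)(C)C[C@H]1O)OC2=O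
F10 | step 9 | (1E,6S,10S)-8,8-dimethyl-5-methylidene-12-oxo-11-oxabicyclo[8.2.1]tridec-1-en-6-yl 4-nitrobenzoate | C=C1CC/C=C2\C[C@H](CC(C)(C)C[C@@H]1OC(=O)c3ccc(cc3)[N+](=O)[O-])OC2=O
F0 | step 3 | none | none
A1 | alternative 1 | 4-[(2S,4E)-4-(4-bromopent-4-en-1-ylidene)-5-oxooxolan-2-yl]-3,3-dimethylbutanal | O=CCC(C)(C)C[C@H]1C/C(=C\CCC(Br)=C)C(=O)O1
A2 | alternative 2 | (5S)-5-[(4S)-4-{[tert-butyl(dimethyl)silyl]oxy}-2,2-dimethyl-5-methylidenenon-8-en-1-yl]-3-methylideneoxolan-2-one | C=CCCC(=C)[C@@H](O[Si](C)(C)C(C)(C)C)CC(C)(C)C[C@H]1CC(=C)C(=O)O1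
A3 | alternative 3 | methyl 1-hydroxy-10,10-dimethyl-2-methylidene-8-oxobicyclo[5.4.0]undec-5-ene-6-carboxylate (racemic) | COC(=O)C1=CCCC(=C)C2(O)CC(C)(C)CC(=O)C12
A4 | alternative 3 | methyl (1E)-8,8-dimethyl-5-methylidene-6,10-dioxocycloundec-1-ene-1-carboxylate | COC(=O)/C1=C/CCC(=C)C(=O)CC(C)(C)CC(=O)C1
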